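**Analysis of the target**

The target 13 is a flavanone: a chroman-4-one in which the benzo ring A (C4a, C5 to C8, C8a) is fused to the dihydropyranone ring C (O1, C2, C3, C4), with ring B, a 3,4-dimethoxyphenyl group, on C2. Ring A carries a free hydroxyl at C5 that is hydrogen-bonded to the C4 carbonyl, methoxy groups at C6 and C7, and hydrogen at C8. The only stereocentre is C2 (S), so there is no neighbouring centre to relay from and it must be set in the absolute sense. C2 is benzylic to an electron-rich ring and is the oxygen-bearing β-carbon of an aryl ketone. Ring C can therefore open to the achiral 2'-hydroxychalcone by β-elimination of the O1 phenoxide under base, or by benzylic ionisation under strong acid, and either path racemises. The rings are electron-rich and oxidisable, and O5 has to be told apart from two methylated neighbours. The difficulty lies less in the skeleton than in assembling the O1–C2–C3 unit without passing through the open enone and in keeping C2 intact afterwards. The strategy rests on O1 linking C8a of ring A to C2: if the C2–O bond is brought in as a carbinol of fixed configuration, ring C can be closed on the other side of the oxygen, at C8a–O1, by arylation at an sp2 carbon in which C2 is a bystander.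

**Retrosynthetic reasoning**

13 to 12 (O5–CH3). The last operation is removal of one methyl group, so 13 is traced to its 5-O-methyl ether 12. This lets ring A come from a symmetrical, purchasable trimethoxyarene. The forward reaction must pick O5 out of five methyl ethers, which the neighbouring C4 carbonyl allows through a six-membered chelate with a boron trihalide. It is placed last because a free peri-phenol would consume base and bind copper in the earlier steps.

12 to 11 (C4 carbonyl to dithioketal). No skeletal bond is cut. The ketone is hidden as the trimethylene dithioketal 11 so that the compound cyclised in the key step is not a β-hydroxy ketone. The forward unmasking has to be neutral and non-oxidising, because 12 is base-labile at C2 and both arenes are electron-rich.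

11 to 10 (C8a–O1, the key disconnection). Ring C is opened at the aryl–oxygen bond, giving the bromo carbinol 10. Cutting C2–O1 instead would mean displacement at a para-methoxybenzylic carbon, with ionisation and scrambling, or an oxa-Michael closure through the achiral enone. Cutting at C8a reduces the stereochemical problem to making one secondary benzylic alcohol. The forward reaction must form an aryl ether at a hindered, electron-rich carbon under basic conditions that the masked C4 makes harmless.

10 to 5 and 8 (C3–C4). C4 is a carbonyl carbon and hence a natural acyl-anion site, and C3 is a methylene that the terminus of an epoxide can supply. The cut divides the molecule into a ring-A half (dithiane 5, used as its lithio derivative 9) and a ring-B half (epoxide 8) of similar size. The forward step must metalate the dithiane without touching the aryl bromide, which calls for a lithium amide rather than an alkyllithium. The hindered anion must then attack the unsubstituted carbon of 8, leaving the benzylic C–O bond and its configuration alone.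

8 to 7 to 6 (epoxide C–O, then the C2–H bond). The epoxide is traced to the bromohydrin 7 and this to the α-bromo ketone 6. Catalyst-controlled reduction of an aryl ketone is among the most dependable ways to set a benzylic carbinol. It uses all the material, where a resolution of the racemic epoxide would discard half. It also avoids acidic epoxidation conditions, which an electron-rich styrene oxide tolerates poorly.

5 to 3 and 4, then 3 to 1 (C4–S bonds and C4–C4a). The dithiane comes from aldehyde 3 and dithiol 4, and the aldehyde from arene 1 by electrophilic formylation through the chloro ether 2. Because 1 is symmetrical the formylation has no regiochemical choice. It places the new carbon ortho to bromine, which is the C4a/C8a relationship the key step needs.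

**Alternatives that were turned down**

Alternative 1: Ring C is cut at three bonds at once (C4a–C4, C4–C3, O1–C2), leading to 2-iodo-3,4,5-trimethoxyphenol A1, 4-ethynyl-1,2-dimethoxybenzene A2 and carbon monoxide A3. In the forward sense PdCl2(PPh3)2 with an amine base would add A1 oxidatively, insert A3, alkynylate the acyl palladium with A2 and close the phenol onto the alkynone in the 6-endo mode. The product would be the flavone 2-(3,4-dimethoxyphenyl)-5,6,7-trimethoxy-4H-chromen-4-one A4.
- For it: it is the most convergent plan, with three bonds and ring C formed in one step from simple partners. A4 is robust, and its O5 methyl group could be removed while no stereocentre is at risk; on both points it is stronger than the chosen route.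
- Against it: A4 is flat, so C2 would have to be created afterwards by enantioselective 1,4-reduction of the C2–C3 double bond of a chromone. That bond is part of a vinylogous ester and a poor hydride acceptor, over-reduction at C4 competes, and the product can racemise by ring opening under the basic conditions such reductions often use. The annulation also has to favour 6-endo over 5-exo closure at an iodide flanked by two ortho substituents.
- Comparison: the chosen route is a few steps longer to the skeleton, but it sets C2 by a standard ketone reduction and then never breaks a bond to it.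

Alternative 2: Here ring A is made, not bought: C8–C8a and C4a–C5 are cut. The partners are 4-chloro-2,3-dimethoxycyclobut-2-en-1-one A5 and tert-butyl{[2,4-cis-(2S)-2-(3,4-dimethoxyphenyl)-6-(tributylstannyl)-3,4-dihydro-2H-pyran-4-yl]oxy}dimethylsilane A6. A Stille coupling (PdCl2(PhCN)2 with a furylphosphine) would form C8–C8a. Warming would open the cyclobutenone to a dienylketene, whose 6π closure at C4a–C5 and tautomerisation would give 2,4-cis-(2S)-4-(tert-butyldimethylsilyloxy)-2-(3,4-dimethoxyphenyl)-6,7-dimethoxychroman-5-ol A7.
- For it: O5 emerges as a free phenol already distinguished from the methylated O6 and O7, so no selective demethylation is needed, which is clearly better than the chosen route. The substitution pattern of ring A is unambiguous, and the thermal step is neutral.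
- Against it: the effort goes into building the one part of 13 that can be purchased. A6 needs its own multi-step asymmetric synthesis with two stereocentres and an enol-ether stannylation. The C4 stereocentre is made only to be destroyed by desilylation and oxidation after A7. Tin is used stoichiometrically.
- Comparison: the chosen route forms one ring and one C–C bond around a bought ring A and controls only the stereocentre the target actually has. Its price is the late demethylation.

Alternative 3: The C2–C3 bond is cut, leading to the diazoketone 2-diazo-1-{2-[(3,4-dimethoxybenzyl)oxy]-4,5-dimethoxy-6-[(triisopropylsilyl)oxy]phenyl}ethanone A8. A chiral dirhodium carboxylate such as Rh2(PTTL)4, in the antipode that leads to the 2S flavanone, would generate a carbene at C3. Insertion into one of the two enantiotopic benzylic C–H bonds would close ring C and set C2, giving (2S)-2-(3,4-dimethoxyphenyl)-6,7-dimethoxy-5-(triisopropylsilyloxy)chroman-4-one A9.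
- For it: ring and stereocentre arise in one catalytic step from an achiral precursor, which is better stereo-economy than the chosen route. O5 is carried as a silyl ether, so the last step would be a mild desilylation rather than a Lewis-acid demethylation.
- Against it: the carbene lies 1,5 to O1, and oxonium ylide formation followed by a 1,2-benzyl shift (a five-membered closure) is a favoured escape for such substrates. The desired insertion is a 1,6-process, inherently less favoured than the 1,5-mode. Enantiocontrol with acceptor-only keto carbenes is much less developed than with donor–acceptor carbenes. Ring B invites aromatic cycloaddition. A8 needs a differentially protected tetra-oxygenated acetophenone that takes several steps.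
- Comparison: the stereo-defining step is also the least predictable one. The chosen strategy separates the two: configuration comes from a reliable reduction, and the risky copper step has no stereochemical consequence.

Key step: step 6

Assumption: flavanone numbering (O1, C2, C3, C4, C4a, C5 to C8, C8a; rings A, B, C) is used for the corresponding atoms of all open-chain precursors, and 1, 4, 6 and all reagents are taken as purchasable.

**Route**

Step 1
Reactants: 1 5-bromo-1,2,3-trimethoxybenzene
Product: 3 6-bromo-2,3,4-trimethoxybenzaldehyde, via chloro(methoxy)methyl arene 2 (not isolated)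
Conditions: Cl2CHOMe, TiCl4, CH2Cl2, 0 °C to rt; then ice-water
Reagents that add atoms: dichloromethyl methyl ether COC(Cl)Cl (formyl carbon); water O (carbonyl oxygen)
Why: Rieche formylation; the two free positions of 1 are equivalent by symmetry and each is para to one methoxy group and ortho to another, so only one aldehyde can form, and it carries the new carbon ortho to bromine. The formyl group deactivates the ring against a second substitution, and hydrolysis of the α-chloro ether 2 on work-up should release 3.

Step 2
Reactants: 3 6-bromo-2,3,4-trimethoxybenzaldehyde; 4 propane-1,3-dithiol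
Product: 5 2-(6-bromo-2,3,4-trimethoxyphenyl)-1,3-dithiane
Conditions: HS(CH2)3SH, cat. BF3·OEt2, CH2Cl2, 0 °C to rt
Reagents that add atoms: none
Why: Lewis-acid-catalysed dithioacetalisation; aldehydes react readily even between two ortho substituents, and the aryl bromide and methyl ethers are inert to BF3·OEt2 at this temperature.

Step 3
Reactants: 6 2-bromo-1-(3,4-dimethoxyphenyl)ethanone
Product: 7 (1R)-2-bromo-1-(3,4-dimethoxyphenyl)ethanol
Conditions: (R)-2-methyl-CBS-oxazaborolidine (10 mol %), BH3·SMe2, THF, 0 °C; then MeOH, aqueous work-up
Reagents that add atoms: none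
Why: Corey–Bakshi–Shibata reduction; the oxazaborolidine binds borane at nitrogen and the ketone at boron with the aryl group in the less hindered position, so hydride is delivered to one face. With the (R)-catalyst an α-halo aryl ketone should give the (R)-halohydrin (R because CH2Br outranks aryl), which is the spatial arrangement needed for (S)-C2.

Step 4
Reactants: 7 (1R)-2-bromo-1-(3,4-dimethoxyphenyl)ethanol
Product: 8 (2R)-2-(3,4-dimethoxyphenyl)oxirane
Conditions: 2 M aq. NaOH, THF, 0 °C to rt
Reagents that add atoms: none
Why: Intramolecular Williamson etherification (3-exo-tet) of the bromohydrin alkoxide; the C–O bond at the stereocentre is not involved, so the configuration is carried over. The basic medium protects the acid-sensitive electron-rich styrene oxide, which is used without delay.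

Step 5
Reactants: 5 2-(6-bromo-2,3,4-trimethoxyphenyl)-1,3-dithiane; 8 (2R)-2-(3,4-dimethoxyphenyl)oxirane
Product: 10 (1S)-2-[2-(6-bromo-2,3,4-trimethoxyphenyl)-1,3-dithian-2-yl]-1-(3,4-dimethoxyphenyl)ethanol, via lithiated dithiane 9 (not isolated)
Conditions: LiN(iPr)2 (commercial solution), THF, –78 to –30 °C; then 8, DMPU, –78 °C to rt; aq. NH4Cl
Reagents that add atoms: none
Why: Corey–Seebach umpolung; the amide base removes the dithiane C–H, by far the most acidic C–H of 5, without the bromine–lithium exchange an alkyllithium would cause, and 5 is kept in slight excess over the base so that no free amide is left to isomerise 8. The sulfur-stabilised anion 9 should open the epoxide by SN2 attack at the unsubstituted CH2; the benzylic C–O bond is untouched, so (R)-8 gives (S)-10 with unchanged spatial arrangement (only the priorities change).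

Step 6
Reactants: 10 (1S)-2-[2-(6-bromo-2,3,4-trimethoxyphenyl)-1,3-dithian-2-yl]-1-(3,4-dimethoxyphenyl)ethanol
Product: 11 (2S)-2-(3,4-dimethoxyphenyl)-5,6,7-trimethoxyspiro[chromane-4,2'-[1,3]dithiane] (the trimethylene dithioketal of 12)
Conditions: CuI (10 mol %), 3,4,7,8-tetramethyl-1,10-phenanthroline (20 mol %), Cs2CO3, toluene (0.05 M), 110 °C, Ar
Reagents that add atoms: none
Why: Cs2CO3 deprotonates the carbinol and the alkoxide binds phenanthroline-ligated monovalent copper; oxidative addition of the C8a–Br bond gives a seven-membered trivalent copper aryl alkoxide, and C–O reductive elimination forms C8a–O1 and returns monovalent copper. The closest known reaction type is the Ullmann-type intramolecular O-arylation of secondary alcohols with aryl bromides to give chromans. Ring C closes in a 6-exo-trig-type mode: oxygen attacks the sp2 carbon C8a, and the C–Br bond that breaks lies outside the new six-membered ring. No stereocentre is created; C2 keeps its configuration because its C–O bond is never broken and, with C4 masked, neither retro-aldol cleavage nor E1cB dehydration through C3 is open. The step needs cyclisation to win over hydrodebromination (β-hydride loss from the copper alkoxide) and over intermolecular etherification; the fully substituted dithiane carbon at C4 holds the alkoxide next to C8a (Thorpe–Ingold effect) and moderate dilution helps. The site of etherification is fixed by the position of bromine, there is only one hydroxyl, and the methyl ethers are inert. The bidentate phenanthroline should out-compete the thioketal sulfur atoms for copper.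

Step 7
Reactants: 11 (2S)-2-(3,4-dimethoxyphenyl)-5,6,7-trimethoxyspiro[chromane-4,2'-[1,3]dithiane]
Product: 12 (2S)-2-(3,4-dimethoxyphenyl)-5,6,7-trimethoxychroman-4-one
Conditions: MeI, CaCO3, MeCN–H2O (9:1), 45 °C
Reagents that add atoms: water O
Why: Alkylative dithiane hydrolysis; S-methylation turns sulfur into a leaving group, and the thionium ion at C4, stabilised by the ortho and para oxygen donors of ring A, is captured by water. The CaCO3-buffered, non-oxidising medium should leave the electron-rich rings and the base-labile C2 centre alone.

Step 8
Reactants: 12 (2S)-2-(3,4-dimethoxyphenyl)-5,6,7-trimethoxychroman-4-one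
Product: 13 (2S)-2-(3,4-dimethoxyphenyl)-5-hydroxy-6,7-dimethoxychroman-4-one
Conditions: BCl3 (1.2 equiv), CH2Cl2, –78 to 0 °C; then ice-water
Reagents that add atoms: none
Why: Chelation-controlled aryl methyl ether cleavage; boron bridges the C4 carbonyl and the peri O5 in a six-membered chelate and chloride removes only that methyl group, while the other four methyl ethers lack such an anchor and should survive at low temperature with about one equivalent of reagent. C2 is not touched as long as ring C stays closed, hence the low temperature and short contact time.

**Compound list**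

1 | 5-bromo-1,2,3-trimethoxybenzene | COc1cc(Br)cc(OC)c1OC | starting material
2 | 1-bromo-2-[chloro(methoxy)methyl]-3,4,5-trimethoxybenzene | COC(Cl)c1c(Br)cc(OC)c(OC)c1OC | intermediate (not isolated)
3 | 6-bromo-2,3,4-trimethoxybenzaldehyde | O=Cc1c(Br)cc(OC)c(OC)c1OC | intermediate
4 | propane-1,3-dithiol | SCCCS | starting material
5 | 2-(6-bromo-2,3,4-trimethoxyphenyl)-1,3-dithiane | COc1cc(Br)c(C2SCCCS2)c(OC)c1OC | intermediate
6 | 2-bromo-1-(3,4-dimethoxyphenyl)ethanone | COc1ccc(C(=O)CBr)cc1OC | starting material
7 | (1R)-2-bromo-1-(3,4-dimethoxyphenyl)ethanol | COc1ccc([C@@H](O)CBr)cc1OC | intermediate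
8 | (2R)-2-(3,4-dimethoxyphenyl)oxirane | COc1ccc([C@@H]2CO2)cc1OC | intermediate
9 | [2-(6-bromo-2,3,4-trimethoxyphenyl)-1,3-dithian-2-yl]lithium | [Li]C1(c2c(Br)cc(OC)c(OC)c2OC)SCCCS1 | intermediate (not isolated)
10 | (1S)-2-[2-(6-bromo-2,3,4-trimethoxyphenyl)-1,3-dithian-2-yl]-1-(3,4-dimethoxyphenyl)ethanol | COc1ccc([C@@H](O)CC2(c3c(Br)cc(OC)c(OC)c3OC)SCCCS2)cc1OC | intermediate
11 | (2S)-2-(3,4-dimethoxyphenyl)-5,6,7-trimethoxyspiro[chromane-4,2'-[1,3]dithiane] | COc1ccc([C@@H]2CC3(SCCCS3)c3c(cc(OC)c(OC)c3OC)O2)cc1OC | intermediate
12 | (2S)-2-(3,4-dimethoxyphenyl)-5,6,7-trimethoxychroman-4-one | COc1ccc([C@@H]2CC(=O)c3c(cc(OC)c(OC)c3OC)O2)cc1OC | intermediate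
13 | (2S)-2-(3,4-dimethoxyphenyl)-5-hydroxy-6,7-dimethoxychroman-4-one | COc1ccc([C@@H]2CC(=O)c3c(cc(OC)c(OC)c3O)O2)cc1OC | target

**Step count and risk**

Total step count: 8. Longest linear sequence: 6 steps (1, 2, 5, 6, 7, 8 from compound 1; the branch 3, 4, 5, 6, 7, 8 from compound 6 is equally long).

Least certain steps:

Step 6 (key step). The bromide at C8a is electron-rich and flanked by the fully substituted C4, so oxidative addition to copper may be slow. The thioketal sulfur atoms may sequester the catalyst. β-Hydride loss from the copper alkoxide may cause hydrodebromination with oxidation of the carbinol.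

Fallback, setting out from 10 and coming back at 12, with sulfur removed before the ring closure:
- 10 is unmasked with MeI and CaCO3 in aqueous MeCN to (3S)-1-(6-bromo-2,3,4-trimethoxyphenyl)-3-(3,4-dimethoxyphenyl)-3-hydroxypropan-1-one F1.
- F1 is reduced at once with NaBH4 in MeOH at low temperature to (1S)-3-(6-bromo-2,3,4-trimethoxyphenyl)-1-(3,4-dimethoxyphenyl)propane-1,3-diol F2, as both epimers at the new carbinol, which is of no consequence.
- Only the C2 hydroxyl of the diol can reach C8a through a six-membered ring. O-arylation with CuI, phenanthroline and Cs2CO3, or, now that sulfur is absent, with Pd(OAc)2 and a bulky biaryl dialkylphosphine, should give (2S)-2-(3,4-dimethoxyphenyl)-5,6,7-trimethoxychroman-4-ol F3.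
- Oxidation of the benzylic alcohol of F3 with Dess–Martin periodinane returns to 12.

Step 5. The amide base may also deprotonate the arene C8–H between bromine and methoxy, leading to loss of bromide and decomposition. The doubly ortho-substituted anion may add sluggishly. Some attack at the benzylic epoxide carbon, or base-induced isomerisation of the epoxide, may erode yield and purity.

Fallback, setting out from 3 and coming back at 10, with no carbanion generated next to the aryl bromide:
- Ohira–Bestmann homologation of 3 (dimethyl (1-diazo-2-oxopropyl)phosphonate, K2CO3, MeOH) gives 1-bromo-2-ethynyl-3,4,5-trimethoxybenzene F4.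
- Acyl Sonogashira coupling with purchased 3,4-dimethoxybenzoyl chloride (COc1ccc(C(Cl)=O)cc1OC; PdCl2(PPh3)2, CuI, Et3N, THF, rt) gives 3-(6-bromo-2,3,4-trimethoxyphenyl)-1-(3,4-dimethoxyphenyl)prop-2-yn-1-one F5. The acid chloride adds to zerovalent palladium far faster than the hindered aryl bromide.
- Double conjugate addition of 4 (NaOMe, MeOH–CH2Cl2) at the alkyne carbon attached to ring A gives 2-[2-(6-bromo-2,3,4-trimethoxyphenyl)-1,3-dithian-2-yl]-1-(3,4-dimethoxyphenyl)ethanone F6.
- Corey–Bakshi–Shibata reduction of F6 with the (R)-catalyst of step 3 and BH3·SMe2 should give 10.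

Step 8. Lewis-acid activation of the chelated ketone may open ring C at C2–O1, by retro-oxa-Michael cleavage or by benzylic ionisation assisted by the para-methoxy group of ring B, and so erode the enantiopurity. Excess reagent or warming may also cleave the neighbouring 6-O-methyl group.

Fallback, setting out from 3 and coming back at 13, in which O5 is differentiated before any stereocentre exists:
- BCl3 in CH2Cl2 cleaves the methoxy group next to the aldehyde of 3 through the same kind of chelate, giving 6-bromo-2-hydroxy-3,4-dimethoxybenzaldehyde F7.
- Benzylation (benzyl bromide, BrCc1ccccc1, K2CO3, DMF) gives 2-(benzyloxy)-6-bromo-3,4-dimethoxybenzaldehyde F8.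
- The chemistry of steps 2, 5, 6 and 7 is repeated in the benzyl series. It passes through 2-[2-(benzyloxy)-6-bromo-3,4-dimethoxyphenyl]-1,3-dithiane F9, then (1S)-2-{2-[2-(benzyloxy)-6-bromo-3,4-dimethoxyphenyl]-1,3-dithian-2-yl}-1-(3,4-dimethoxyphenyl)ethanol F10, then (2S)-5-(benzyloxy)-2-(3,4-dimethoxyphenyl)-6,7-dimethoxyspiro[chromane-4,2'-[1,3]dithiane] F11, and finally (2S)-5-(benzyloxy)-2-(3,4-dimethoxyphenyl)-6,7-dimethoxychroman-4-one F12.
- Hydrogenolysis of F12 (H2, Pd/C, EtOAc) under neutral conditions then gives 13.

**Further compounds**

F1 | step 6 | (3S)-1-(6-bromo-2,3,4-trimethoxyphenyl)-3-(3,4-dimethoxyphenyl)-3-hydroxypropan-1-one | COc1ccc([C@@H](O)CC(=O)c2c(Br)cc(OC)c(OC)c2OC)cc1OC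
F2 | step 6 | (1S)-3-(6-bromo-2,3,4-trimethoxyphenyl)-1-(3,4-dimethoxyphenyl)propane-1,3-diol (both C3 epimers) | COc1ccc([C@@H](O)CC(O)c2c(Br)cc(OC)c(OC)c2OC)cc1OC
F3 | step 6 | (2S)-2-(3,4-dimethoxyphenyl)-5,6,7-trimethoxychroman-4-ol (both C4 epimers) | COc1ccc([C@@H]2CC(O)c3c(cc(OC)c(OC)c3OC)O2)cc1OC
F4 | step 5 | 1-bromo-2-ethynyl-3,4,5-trimethoxybenzene | C#Cc1c(Br)cc(OC)c(OC)c1OC
F5 | step 5 | 3-(6-bromo-2,3,4-trimethoxyphenyl)-1-(3,4-dimethoxyphenyl)prop-2-yn-1-one | COc1ccc(C(=O)C#Cc2c(Br)cc(OC)c(OC)c2OC)cc1OC
F6 | step 5 | 2-[2-(6-bromo-2,3,4-trimethoxyphenyl)-1,3-dithian-2-yl]-1-(3,4-dimethoxyphenyl)ethanone | COc1ccc(C(=O)CC2(c3c(Br)cc(OC)c(OC)c3OC)SCCCS2)cc1OC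
F7 | step 8 | 6-bromo-2-hydroxy-3,4-dimethoxybenzaldehyde | COc1cc(Br)c(C=O)c(O)c1OC
F8 | step 8 | 2-(benzyloxy)-6-bromo-3,4-dimethoxybenzaldehyde | COc1cc(Br)c(C=O)c(OCc2ccccc2)c1OC
F9 | step 8 | 2-[2-(benzyloxy)-6-bromo-3,4-dimethoxyphenyl]-1,3-dithiane | COc1cc(Br)c(C2SCCCS2)c(OCc2ccccc2)c1OC
F10 | step 8 | (1S)-2-{2-[2-(benzyloxy)-6-bromo-3,4-dimethoxyphenyl]-1,3-dithian-2-yl}-1-(3,4-dimethoxyphenyl)ethanol | COc1ccc([C@@H](O)CC2(c3c(Br)cc(OC)c(OC)c3OCc3ccccc3)SCCCS2)cc1OC
F11 | step 8 | (2S)-5-(benzyloxy)-2-(3,4-dimethoxyphenyl)-6,7-dimethoxyspiro[chromane-4,2'-[1,3]dithiane] | COc1ccc([C@@H]2CC3(SCCCS3)c3c(cc(OC)c(OC)c3OCc3ccccc3)O2)cc1OC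
F12 | step 8 | (2S)-5-(benzyloxy)-2-(3,4-dimethoxyphenyl)-6,7-dimethoxychroman-4-one | COc1ccc([C@@H]2CC(=O)c3c(cc(OC)c(OC)c3OCc3ccccc3)O2)cc1OC
A1 | alternative 1 | 2-iodo-3,4,5-trimethoxyphenol | COc1cc(O)c(I)c(OC)c1OC
A2 | alternative 1 | 4-ethynyl-1,2-dimethoxybenzene | C#Cc1ccc(OC)c(OC)c1
A3 | alternative 1 | carbon monoxide | [C-]#[O+]
A4 | alternative 1 | 2-(3,4-dimethoxyphenyl)-5,6,7-trimethoxy-4H-chromen-4-one | COc1ccc(-c2cc(=O)c3c(OC)c(OC)c(OC)cc3o2)cc1OC
A5 | alternative 2 | 4-chloro-2,3-dimethoxycyclobut-2-en-1-one | COC1=C(OC)C(Cl)C1=O
A6 | alternative 2 | tert-butyl{[2,4-cis-(2S)-2-(3,4-dimethoxyphenyl)-6-(tributylstannyl)-3,4-dihydro-2H-pyran-4-yl]oxy}dimethylsilane | COc1ccc([C@@H]2C[C@H](O[Si](C)(C)C(C)(C)C)C=C([Sn](CCCC)(CCCC)CCCC)O2)cc1OC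
A7 | alternative 2 | 2,4-cis-(2S)-4-(tert-butyldimethylsilyloxy)-2-(3,4-dimethoxyphenyl)-6,7-dimethoxychroman-5-ol | COc1ccc([C@@H]2C[C@H](O[Si](C)(C)C(C)(C)C)c3c(cc(OC)c(OC)c3O)O2)cc1OC
A8 | alternative 3 | 2-diazo-1-{2-[(3,4-dimethoxybenzyl)oxy]-4,5-dimethoxy-6-[(triisopropylsilyl)oxy]phenyl}ethanone | COc1ccc(COc2cc(OC)c(OC)c(O[Si](C(C)C)(C(C)C)C(C)C)c2C(=O)C=[N+]=[N-])cc1OC
A9 | alternative 3 | (2S)-2-(3,4-dimethoxyphenyl)-6,7-dimethoxy-5-(triisopropylsilyloxy)chroman-4-one | COc1ccc([C@@H]2CC(=O)c3c(cc(OC)c(OC)c3O[Si](C(C)C)(C(C)C)C(C)C)O2)cc1OC
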